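## Analysis of the target

The target 33 is an α-methylene-γ-butyrolactone, cis-fused through C6–C7 to a cycloheptane that also carries a tertiary carbinol with a (Z)-but-2-enoyl group, a secondary 3-methylbutanoate (isovalerate), a free secondary hydroxyl and a methyl group. The atoms are numbered as follows: C1 is the ring carbon with the hydroxyl and the acyl chain C2(=O)–C3=C4–CH3; C5 the ring CH–O-isovalerate; C6 the ring CH–O of the lactone; C7 the ring-fusion CH; C8 the ring CH2; C9 the ring CHOH; C10 the ring CH(CH3); C11, C12 and C13 the lactone α-carbon, carbonyl carbon and exocyclic methylene. Six of the seven ring carbons are stereocentres (1S,5S,6R,7S,9R,10S): the C6 oxygen, the C7–C11 bond, the C10 methyl and the C1 hydroxyl lie on one face (called α below), the C5 acyloxy group, the C9 hydroxyl and the C1 acyl group on the other (β). The sensitive groups are the methylene lactone (a Michael acceptor), the Z-enone next to a tertiary α-hydroxyl (isomerisation, α-ketol shift) and an ester flanked by free hydroxyls (acyl migration). The difficulty is a seven-membered carbocycle with six stereocentres, one of them fully substituted, that must be built without a rigid template, together with five oxygen functions of four kinds that must be told apart. The strategy rests on one structural fact: the C6 oxygen, the C7 branch and the C10 methyl are mutually cis, C1 carries a carboxyl-level carbon (C2) and C9 is oxygenated, which is the substitution pattern of a cyclohepta-1,4-diene-1-carboxylate (C1=C5, C8=C9 as an enol ether) formed from an (E)-vinylcarbenoid (C2–C1–C5=C6–O) and a 2-silyloxy diene (C10=C9(O)–C8=C7–C11–C12).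

## Retrosynthetic reasoning

**C2–C3 (33 ← 32 ← 31 ← 29 + 30).** The Z-enone is the most fragile group, so it is formed last but one, and the C9 silyl ether is removed last. The C2–C3 bond is cut between an aldehyde at C2 (29) and the (Z)-propenyl halide 30. Forward, an aldehyde-selective chromium-mediated alkenylation must spare the lactone, the isovalerate and the methylene lactone, and oxidation of carbinol 31 must not isomerise the double bond.

**C5–O (29 ← 28 ← 27).** The isovalerate oxygen at C5 is β and the C1 hydroxyl is α, a trans relationship that an α-epoxide (27) delivers if the carboxylate attacks C5 with inversion. The cut is made here because C1 cannot be inverted. The primary C2 hydroxyl of 27 serves as the anchor for a titanium alkoxide, which steers the nucleophile to the distal carbon C5 and away from the tertiary C1. Diol 28 is then oxidised at C2 to 29.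

**C11=C13 and the C2 protecting group (27 ← 26 ← 24 ← 23).** The methylene carbon is added to the lactone enolate of 23 as an aminomethyl group (24) and unmasked by elimination (26). This is placed before the isovalerate enters, because a second enolisable ester would make the enolate step unselective. The C2 ether is cleaved oxidatively afterwards.

**Lactone and epoxide (23 ← 20 ← 19).** The O–C12 lactone bond comes from oxidation of the primary C12 alcohol in the presence of the cis C6 hydroxyl. Before that, the same C6 hydroxyl (α) directs a metal-catalysed epoxidation of C1=C5 to the α-face. The order matters: the hydroxyl is needed free as a directing group first and is then consumed by the lactone.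

**Redox and protecting-group adjustment (19 ← 18 ← 17 ← 16).** The C2 ester of 16 is reduced to the allylic alcohol 17 early, since no later reagent could reduce it beside a lactone and an isovalerate. As a PMB ether (18) it neither directs the epoxidation nor is oxidised with C12. The two TBS ethers (O6, O12) are removed together to give 19, while the more robust TIPS ether at O9 stays.

**C9 (16 ← 15 ← 14 ← 13).** The enol ether of 13 is the masked C9 ketone. Cleaving it gives 14, and a reagent-controlled reduction sets the β-hydroxyl of 15, trans to the C10 methyl. This is done while C1=C5 is still an unreactive enoate, and before an epoxide is present that a β,γ-keto group would open by elimination.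

**Key disconnection (13 ← 11 + 5, through 12).** Bonds C1–C10 and C6–C7 are cut. Forward, the vinylcarbenoid from 11 cyclopropanates the enol ether alkene C9=C10 of 5 (bonds C1–C10, C1–C9) and the cis-divinylcyclopropane 12 rearranges (C6–C7 formed, C1–C9 broken). This gives the ring, the three cis stereocentres C6, C7 and C10 in one enantioselective step, C9 at the ketone level, C1=C5 ready for oxygenation and C2 as an ester.

**Carbenoid precursor (11 ← 9 ← 7 + 8; 7 ← 6).** The C5=C6 enol ether is cut back to an aldol adduct 9 of the diazo ester 7 and the silyloxy aldehyde 8. Dehydration of 9 through its phosphate 10 forms the double bond in conjugation and with E geometry, which direct enol silylation of an aldehyde would not guarantee. Compound 7 comes from the amino ester salt 6.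

**Diene (5 ← 4 ← 2 + 3; 2 ← 1).** The enol ether is cut back to enone 4, whose C7=C8 double bond is made by cross-metathesis of the silylated butenol 2 with the vinyl ketone 3. Forward, the enolisation must be α′-selective and give the Z enol ether.

## Alternatives that were turned down

**Alternative 1: ring closure by an allylchromium addition with lactonisation in the same step.**
- Disconnection: C6–C7 and the lactone O–C12 bond.
- Forward key step: the acyclic bromomethyl enoate aldehyde A1 would be treated with a divalent chromium salt. The allylchromium formed at C13 would add through its γ-carbon C7 to the C6 aldehyde, closing the cycloheptane, and the chromium alkoxide would attack the methyl ester to give the bicyclic methylene lactone A2.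
- For it: one step would close the carbocycle, set C6 and C7 and deliver the finished α-methylene lactone. On that point it is stronger than the chosen route, which spends three steps on lactone and methylene (steps 15 to 17).
- Against it: A1 must already hold C1 (fully substituted), C5, C9 and C10, four stereocentres to be set one by one in an open chain. Its α-acyloxy aldehyde is prone to epimerisation and acyl shift. A seven-membered ring is closed against an entropic penalty. The configuration at C7 relative to C9 and C10 depends only on the shape of a medium-ring transition state.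
- Comparison: the chosen strategy has no comparable late shortcut for the lactone, but it makes the ring and three stereocentres catalytically from two achiral fragments in seven steps, where this alternative needs a long stereocontrolled chain synthesis before its key step.

**Alternative 2: ring contraction of an oxepanone by an ester-enolate Claisen rearrangement.**
- Disconnection: C1–C10, with the O–C8 bond restored in the retrosynthetic direction.
- Forward key step: the seven-membered lactone A3 would be converted by an amide base and a silyl chloride into its silyl ketene acetal, which would rearrange through a boat to the cycloheptene acid A4.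
- For it: the fully substituted C1 with its oxygen and the C10 methyl would be set together by a stereospecific sigmatropic shift. That is stronger than the chosen route at C1, where an epoxidation and a regioselective opening are needed.
- Against it: A3 needs four stereocentres, a Z-propenyl group and a seven-membered lactonisation before the key step. Its enolate has a β-oxygen at C5 and can eliminate. A4 has no oxygen at C9, and hydration of the C8=C9 ring alkene has no clear regiochemical bias. The acid must still become the Z-enone.
- Comparison: the chosen strategy brings C9 in oxygenated and reaches the ring much earlier; in exchange it accepts a two-step oxygenation of C1=C5.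

**Alternative 3: closure of C9–C10 by an allylsilane–aldehyde cyclisation.**
- Disconnection: C9–C10.
- Forward key step: a Lewis acid would activate the C9 aldehyde of lactone A5, and its (Z)-crotylsilane would attack through C10 with loss of silicon, giving the cycloheptane A6 with an exocyclic C1=C2 methylene.
- For it: the lactone is in place early, the C9 hydroxyl and C10 methyl arise in the ring-closing step, and dihydroxylation of the exocyclic alkene would put oxygen on C1 and C2 with no regiochemical question. On that last point it is as strong as or stronger than the chosen route.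
- Against it: the trans relation of C9–OH and C10–CH3, and their relation to C5–C7, depend on the competition of synclinal and antiperiplanar transition states in a seven-membered closure, for which no bias can be named. The face of the later dihydroxylation at C1 is likewise open, since the two flanking substituents lie on opposite faces. A5 needs three stereocentres and a stereodefined trisubstituted allylsilane beforehand.
- Comparison: the chosen strategy fixes C6, C7 and C10 by alkene geometry and a chiral catalyst, and each later centre is set by a named directing element.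

Key step: step 7

Assumptions (remarks on the chemistry):
- The sense of induction of Rh2(R-DOSP)4 in step 7 is taken to be the one established for this catalyst with donor/acceptor carbenoids and terminal or 1,1-disubstituted alkenes. If the trisubstituted enol ether reversed it, Rh2(S-DOSP)4 would be used with nothing else changed.
- Compounds 1, 3, 6, 8 and 30 are taken as commercial.

Names of ring compounds use the atom numbers of the target (ring: C1, C5, C6, C7, C8, C9, C10) and α/β as defined above. TBS = tert-butyldimethylsilyl, TIPS = triisopropylsilyl, PMB = 4-methoxybenzyl.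

## Route

Step 1
Reactants: 1 but-3-en-1-ol
Product: 2 tert-butyl(but-3-en-1-yloxy)dimethylsilane
Conditions: TBSCl, imidazole, CH2Cl2, 0 °C to rt
Reagents that add atoms: tert-butyldimethylsilyl chloride, CC(C)(C)[Si](C)(C)Cl
Why: Standard silylation of a primary alcohol; the ether masks the future C12 hydroxyl through the carbenoid step and is later removed together with the C6 silyl ether.

Step 2
Reactants: 2 tert-butyl(but-3-en-1-yloxy)dimethylsilane; 3 pent-1-en-3-one
Product: 4 (E)-7-(tert-butyldimethylsilyloxy)hept-4-en-3-one
Conditions: second-generation Hoveyda–Grubbs catalyst RuCl2(H2IMes)(=CH-C6H4-2-O-i-Pr) (3 mol%), 3 (3 equiv), CH2Cl2, 40 °C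
Reagents that add atoms: none
Why: Olefin cross-metathesis of a terminal alkene with an electron-poor vinyl ketone, a pairing in which the enone does not homodimerise readily and the conjugated product forms as the E isomer; ethene is lost.

Step 3
Reactants: 4 (E)-7-(tert-butyldimethylsilyloxy)hept-4-en-3-one
Product: 5 (2Z,4E)-3,7-bis(tert-butyldimethylsilyloxy)hepta-2,4-diene
Conditions: TBSOTf, Et3N, CH2Cl2, −78 to 0 °C
Reagents that add atoms: tert-butyldimethylsilyl trifluoromethanesulfonate, CC(C)(C)[Si](C)(C)OS(=O)(=O)C(F)(F)F
Why: Soft enolisation of the ethyl ketone (silyl triflate, amine) removes an α′-proton and gives the cross-conjugated silyl enol ether with methyl cis to oxygen (Z), as is usual for ethyl ketones; this geometry later places the C10 methyl trans to both alkenyl groups of the cyclopropane.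

Step 4
Reactants: 6 glycine methyl ester hydrochloride
Product: 7 methyl diazoacetate
Conditions: NaNO2, cat. H2SO4, CH2Cl2/H2O, −5 °C
Reagents that add atoms: sodium nitrite, [Na+].[O-]N=O
Why: Diazotisation of an α-amino ester; the diazonium ion loses the acidic α-proton and the diazo ester is extracted into the organic layer as it forms, and is used as a solution.

Step 5
Reactants: 7 methyl diazoacetate; 8 (tert-butyldimethylsilyloxy)acetaldehyde
Product: 9 methyl 4-(tert-butyldimethylsilyloxy)-2-diazo-3-hydroxybutanoate (racemic)
Conditions: DBU (10 mol%), MeCN, 0 °C to rt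
Reagents that add atoms: none
Why: Amidine-catalysed aldol-type addition of the diazo ester C–H to an aldehyde; the carbinol centre is racemic and disappears in step 6.

Step 6
Reactants: 9 methyl 4-(tert-butyldimethylsilyloxy)-2-diazo-3-hydroxybutanoate
Product: 11 methyl (E)-2-diazo-4-(tert-butyldimethylsilyloxy)but-3-enoate, via dichlorophosphate 10 (not isolated)
Conditions: POCl3, Et3N, CH2Cl2, 0 °C
Reagents that add atoms: none
Why: Dehydration of a β-hydroxy α-diazo ester by phosphorylation and amine-induced anti elimination; the conformer with the silyloxy group anti to the diazo ester carbon should give the E enol ether, the geometry on which the C6 configuration depends.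

Step 7
Reactants: 11 methyl (E)-2-diazo-4-(tert-butyldimethylsilyloxy)but-3-enoate; 5 (2Z,4E)-3,7-bis(tert-butyldimethylsilyloxy)hepta-2,4-diene
Product: 13 methyl (3R,4R,7R)-3,6-bis(tert-butyldimethylsilyloxy)-4-[2-(tert-butyldimethylsilyloxy)ethyl]-7-methylcyclohepta-1,5-diene-1-carboxylate (route numbering: ester on C1; C1=C5; 6α-OTBS; 7α-CH2CH2OTBS; C8=C9 silyl enol ether; 10α-methyl), via cis-divinylcyclopropane 12 (not isolated)
Conditions: Rh2(R-DOSP)4 [dirhodium tetrakis((R)-N-(4-dodecylphenylsulfonyl)prolinate)] (1 mol%), 5 (1.5 equiv), slow addition of 11, hexane, −78 °C; then rt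
Reagents that add atoms: none
Why: The dirhodium tetraprolinate extrudes N2 from 11 and gives a rhodium-bound vinylcarbene whose electrophilic carbon C1 attacks C10 of the silyl enol ether of 5, the most nucleophilic alkene, with positive charge developing at the oxygen-stabilised C9 before the cyclopropane closes (C1–C10 and C1–C9). The closest known reaction type is the tandem cyclopropanation/Cope rearrangement (formal [4+3] cycloaddition) of vinyldiazoacetates with 1,3-dienes and 2-silyloxy dienes under chiral dirhodium carboxylates; a diene whose enol ether alkene carries a terminal methyl is a more substituted member of that class. The alkenyl (donor) group of the carbenoid and the alkenyl group on C9 end up cis, so 12 is a cis-divinylcyclopropane and should rearrange at or below room temperature through a boat-shaped [3,3] transition state in which C6–C7 forms as the strained C1–C9 bond breaks. The seven-membered ring is therefore closed by expansion of the three-membered ring and not by an end-to-end cyclisation. C10 is fixed in the cyclopropanation, its absolute configuration by the chiral catalyst (face of the carbenoid and orientation of the alkene) and its relation to the alkenyl groups by the Z geometry of the enol ether (methyl cis to oxygen, hence trans to both alkenyl groups). C6 and C7 are fixed in the Cope step by the E geometry of both alkene termini, which in the boat places the C6 silyloxy group and the C7 chain on the outside, cis to each other and cis to the C10 methyl. The step needs site selectivity (enol ether over the E-disubstituted C7=C8 alkene, which donor/acceptor carbenoids cyclopropanate poorly, and over C–H insertion), carbenoid instead of vinylogous reactivity (E substituent at the vinyl terminus, hydrocarbon solvent), the cis-divinyl diastereomer (donor group cis to the alkene substituent) and enantioselectivity (catalyst).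

Step 8
Reactants: 13 cycloheptadiene ester
Product: 14 keto ester (C9 ketone; C8 methylene; C1=C5 enoate; 6α-OTBS; 7α-CH2CH2OTBS; 10α-methyl)
Conditions: Bu4NF (1.05 equiv), AcOH (1.5 equiv), THF, −78 °C
Reagents that add atoms: none
Why: Fluoride cleaves the Si–O bond of the enol ether far faster than those of the alkyl silyl ethers at −78 °C, and the acetic acid protonates the enolate at C8 before it can equilibrate towards C10; no stereocentre is formed and the epimerisable C10 sees no free base.

Step 9
Reactants: 14 keto ester
Product: 15 9β-hydroxy ester (9R; C9–OH trans to the C10 methyl)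
Conditions: (S)-1-methyl-3,3-diphenyltetrahydro-1H,3H-pyrrolo[1,2-c][1,3,2]oxazaborole (0.5 equiv), BH3·SMe2, CH2Cl2, −40 to −20 °C
Reagents that add atoms: none
Why: Corey–Bakshi–Shibata reduction: the oxazaborolidine binds the ketone anti to the α-branched C10 side and delivers hydride to the Si (α) face of C9, so the hydroxyl is β (9R) by reagent control against the substrate's own preference for attack anti to the methyl. The medium is Lewis acidic and not basic, so C10 is not epimerised, and the enoate is inert to borane at this temperature.

Step 10
Reactants: 15 9β-hydroxy ester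
Product: 16 9β-triisopropylsilyl ether
Conditions: TIPSOTf, 2,6-lutidine, CH2Cl2, 0 °C
Reagents that add atoms: triisopropylsilyl trifluoromethanesulfonate, CC(C)[Si](C(C)C)(C(C)C)OS(=O)(=O)C(F)(F)F
Why: Silyl triflate silylation of a hindered secondary alcohol; the TIPS ether is chosen because it outlasts the removal of the two TBS ethers and every later oxidation and falls only in the last step.

Step 11
Reactants: 16 9β-triisopropylsilyl ether
Product: 17 allylic alcohol (C2 hydroxymethyl on C1; C1=C5; 6α-OTBS; 7α-CH2CH2OTBS; 9β-OTIPS; 10α-methyl)
Conditions: i-Bu2AlH (2.5 equiv), CH2Cl2, −78 °C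
Reagents that add atoms: none
Why: 1,2-Reduction of the enoate by an aluminium hydride at low temperature; C2 is brought to the alcohol level now because later a lactone and an isovalerate are present that no ester reduction could spare.

Step 12
Reactants: 17 allylic alcohol
Product: 18 C2 4-methoxybenzyl ether
Conditions: NaH, PMBCl, cat. Bu4NI, DMF, 0 °C to rt
Reagents that add atoms: 4-methoxybenzyl chloride, COc1ccc(CCl)cc1
Why: Williamson ether synthesis; the PMB ether keeps the primary allylic oxygen from competing as a directing group in step 14 and from being oxidised in step 15, and it can be removed oxidatively beside an epoxide and a lactone.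

Step 13
Reactants: 18 C2 4-methoxybenzyl ether
Product: 19 6α,12-diol (C2 OPMB; 9β-OTIPS)
Conditions: HF·pyridine, pyridine, THF, 0 °C to rt
Reagents that add atoms: none
Why: Buffered HF removes the primary and the allylic secondary TBS ethers and leaves the bulkier secondary TIPS ether, in line with the usual order of silyl ether lability; the PMB ether is inert.

Step 14
Reactants: 19 6α,12-diol
Product: 20 1α,5α-epoxy-6α,12-diol
Conditions: VO(acac)2 (5 mol%), t-BuOOH, CH2Cl2, 0 °C to rt
Reagents that add atoms: tert-butyl hydroperoxide, CC(C)(C)OO
Why: Hydroxyl-directed epoxidation: the allylic C6 alkoxide binds vanadium and the peroxide oxygen is delivered to the same (α) face of C1=C5, a delivery that is dependable for cyclohept-2-enols. This sets C1 (oxygen α) and places an α-oxygen at C5 for later inversion; the remote primary hydroxyl does not direct.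

Step 15
Reactants: 20 1α,5α-epoxy-6α,12-diol
Product: 23 cis-fused epoxy γ-lactone (O6–C12; 1α,5α-epoxide; C2 OPMB; 9β-OTIPS), via hydroxy aldehyde 21 (not isolated), via lactol 22 (not isolated)
Conditions: TEMPO (20 mol%), PhI(OAc)2 (2.5 equiv), CH2Cl2, rt
Reagents that add atoms: none
Why: Oxoammonium (TEMPO) oxidation is selective for the primary alcohol; the aldehyde 21 is trapped by the cis C6 hydroxyl as lactol 22, which is oxidised on to the lactone. No vicinal diol is present, so the iodine reagent cannot cleave a glycol.

Step 16
Reactants: 23 cis-fused epoxy γ-lactone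
Product: 24 C11-(dimethylaminomethyl) lactone (C11 epimers)
Conditions: LiN(i-Pr)2, THF, −78 °C; then CH2=NMe2+ I−, −78 to 0 °C
Reagents that add atoms: N,N-dimethylmethyleneiminium iodide (Eschenmoser's salt), C=[N+](C)C.[I-]
Why: Mannich reaction of the lactone enolate brings in C13; the lactone α-methylene is the only acidic site, the epoxide is inert to the amide base at −78 °C, and the configuration at C11 is of no consequence.

Step 17
Reactants: 24 C11-(dimethylaminomethyl) lactone
Product: 26 α-methylene lactone (1α,5α-epoxide; C2 OPMB; 9β-OTIPS), via trimethylammonium iodide 25 (not isolated)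
Conditions: MeI, THF, rt; then aq. NaHCO3, CH2Cl2
Reagents that add atoms: none
Why: Quaternisation and base-induced elimination of trimethylamine give the exocyclic alkene; this is done while the lactone is still the only ester in the molecule.

Step 18
Reactants: 26 α-methylene lactone
Product: 27 2,3-epoxy alcohol (free C2–OH; 1α,5α-epoxide)
Conditions: DDQ, CH2Cl2/pH 7 buffer, 0 °C
Reagents that add atoms: none
Why: Oxidative cleavage of the PMB ether (hydride abstraction, hydrolysis of the oxocarbenium ion) under buffered conditions frees the primary hydroxyl without touching epoxide, lactone or the electron-poor alkene.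

Step 19
Reactants: 27 2,3-epoxy alcohol
Product: 28 5β-(3-methylbutanoyloxy) 1α,2-diol
Conditions: Ti(O-i-Pr)4 (1.5 equiv), 3-methylbutanoic acid (3 equiv), CH2Cl2, rt
Reagents that add atoms: 3-methylbutanoic acid (isovaleric acid), CC(C)CC(=O)O
Why: Titanium alkoxide-mediated opening of a 2,3-epoxy alcohol by a carboxylic acid: the C2 alkoxide and the epoxide oxygen chelate titanium, and the metal-bound carboxylate attacks the distal carbon C5 from the β-face with inversion (SN2). C1 is fully substituted and closed to backside attack, so the result is C5–O β and C1–OH α.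

Step 20
Reactants: 28 5β-(3-methylbutanoyloxy) 1α,2-diol
Product: 29 α-hydroxy aldehyde (C2 = CHO)
Conditions: SO3·pyridine, DMSO, i-Pr2NEt, CH2Cl2, 0 °C
Reagents that add atoms: none
Why: Parikh–Doering oxidation takes the primary alcohol to the aldehyde without the glycol cleavage that iodine-based oxidants can cause in a 1,2-diol; the tertiary hydroxyl is inert, and the step removes at once the hydroxyl to which the isovalerate could migrate.

Step 21
Reactants: 29 α-hydroxy aldehyde; 30 (Z)-1-bromoprop-1-ene
Product: 31 (Z)-allylic alcohol (C2 carbinol, both epimers)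
Conditions: CrCl2 (6 equiv), NiCl2 (2 mol%), DMF, rt
Reagents that add atoms: none
Why: Nozaki–Hiyama–Kishi reaction: zerovalent nickel inserts into the C–Br bond with retention, transmetalation to trivalent chromium gives the (Z)-alkenylchromium, and this adds to aldehydes only, leaving lactone, isovalerate and methylene lactone untouched. The new carbinol centre is removed in step 22.

Step 22
Reactants: 31 (Z)-allylic alcohol
Product: 32 9-O-triisopropylsilyl ether of the target
Conditions: Dess–Martin periodinane, NaHCO3, CH2Cl2, 0 °C
Reagents that add atoms: none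
Why: Dess–Martin oxidation under bicarbonate buffer converts the allylic alcohol to the enone with neither acid nor base strong enough to isomerise the Z double bond; the tertiary C1 hydroxyl cannot be oxidised.

Step 23
Reactants: 32 9-O-triisopropylsilyl ether of the target
Product: 33 target, (3aS,5R,6S,7S,8S,8aR)-7-[(2Z)-but-2-enoyl]-5,7-dihydroxy-6-methyl-3-methylidene-2-oxooctahydro-2H-cyclohepta[b]furan-8-yl 3-methylbutanoate
Conditions: HF·pyridine, pyridine, THF, 0 °C to rt
Reagents that add atoms: none
Why: Fluoride-assisted cleavage of the Si–O bond with buffered HF, conditions that are neither basic nor nucleophilic towards the methylene lactone and the enone; no stereocentre is touched.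

## Compound list

1 | but-3-en-1-ol | C=CCCO | starting material
2 | tert-butyl(but-3-en-1-yloxy)dimethylsilane | C=CCCO[Si](C)(C)C(C)(C)C | intermediate
3 | pent-1-en-3-one | CCC(=O)C=C | starting material
4 | (E)-7-(tert-butyldimethylsilyloxy)hept-4-en-3-one | CCC(=O)/C=C/CCO[Si](C)(C)C(C)(C)C | intermediate
5 | (2Z,4E)-3,7-bis(tert-butyldimethylsilyloxy)hepta-2,4-diene | C/C=C(O[Si](C)(C)C(C)(C)C)/C=C/CCO[Si](C)(C)C(C)(C)C | intermediate
6 | glycine methyl ester hydrochloride | COC(=O)C[NH3+].[Cl-] | starting material
7 | methyl diazoacetate | COC(=O)C=[N+]=[N-] | intermediate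
8 | (tert-butyldimethylsilyloxy)acetaldehyde | O=CCO[Si](C)(C)C(C)(C)C | starting material
9 | methyl 4-(tert-butyldimethylsilyloxy)-2-diazo-3-hydroxybutanoate (racemic) | COC(=O)C(=[N+]=[N-])C(O)CO[Si](C)(C)C(C)(C)C | intermediate
10 | methyl 4-(tert-butyldimethylsilyloxy)-3-(dichlorophosphoryloxy)-2-diazobutanoate (racemic, not isolated) | COC(=O)C(=[N+]=[N-])C(OP(=O)(Cl)Cl)CO[Si](C)(C)C(C)(C)C | intermediate
11 | methyl (E)-2-diazo-4-(tert-butyldimethylsilyloxy)but-3-enoate | COC(=O)C(=[N+]=[N-])/C=C/O[Si](C)(C)C(C)(C)C | intermediate
12 | methyl (1S,2R,3R)-2-(tert-butyldimethylsilyloxy)-1-[(E)-2-(tert-butyldimethylsilyloxy)ethenyl]-2-[(E)-4-(tert-butyldimethylsilyloxy)but-1-en-1-yl]-3-methylcyclopropane-1-carboxylate (alkenyl groups cis, methyl trans to them; not isolated) | COC(=O)[C@@]1(/C=C/O[Si](C)(C)C(C)(C)C)[C@@H](C)[C@]1(O[Si](C)(C)C(C)(C)C)/C=C/CCO[Si](C)(C)C(C)(C)C | intermediate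
13 | methyl (3R,4R,7R)-3,6-bis(tert-butyldimethylsilyloxy)-4-[2-(tert-butyldimethylsilyloxy)ethyl]-7-methylcyclohepta-1,5-diene-1-carboxylate | COC(=O)C1=C[C@H](O[Si](C)(C)C(C)(C)C)[C@H](CCO[Si](C)(C)C(C)(C)C)C=C(O[Si](C)(C)C(C)(C)C)[C@@H]1C | intermediate
14 | keto ester: methyl ester on C1, C1=C5, 6α-OTBS, 7α-(2-TBSO-ethyl), C9 ketone, 10α-methyl | COC(=O)C1=C[C@H](O[Si](C)(C)C(C)(C)C)[C@H](CCO[Si](C)(C)C(C)(C)C)CC(=O)[C@@H]1C | intermediate
15 | 9β-hydroxy ester (9R): as 14 with C9–OH β | COC(=O)C1=C[C@H](O[Si](C)(C)C(C)(C)C)[C@H](CCO[Si](C)(C)C(C)(C)C)C[C@@H](O)[C@@H]1C | intermediate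
16 | 9β-triisopropylsilyl ether of 15 | COC(=O)C1=C[C@H](O[Si](C)(C)C(C)(C)C)[C@H](CCO[Si](C)(C)C(C)(C)C)C[C@@H](O[Si](C(C)C)(C(C)C)C(C)C)[C@@H]1C | intermediate
17 | allylic alcohol: C2 hydroxymethyl on C1, C1=C5, 6α-OTBS, 7α-(2-TBSO-ethyl), 9β-OTIPS, 10α-methyl | OCC1=C[C@H](O[Si](C)(C)C(C)(C)C)[C@H](CCO[Si](C)(C)C(C)(C)C)C[C@@H](O[Si](C(C)C)(C(C)C)C(C)C)[C@@H]1C | intermediate
18 | C2 4-methoxybenzyl ether of 17 | COc1ccc(COCC2=C[C@H](O[Si](C)(C)C(C)(C)C)[C@H](CCO[Si](C)(C)C(C)(C)C)C[C@@H](O[Si](C(C)C)(C(C)C)C(C)C)[C@@H]2C)cc1 | intermediate
19 | 6α,12-diol: C2 OPMB, C1=C5, 6α-OH, 7α-(2-hydroxyethyl), 9β-OTIPS, 10α-methyl | COc1ccc(COCC2=C[C@H](O)[C@H](CCO)C[C@@H](O[Si](C(C)C)(C(C)C)C(C)C)[C@@H]2C)cc1 | intermediate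
20 | 1α,5α-epoxy-6α,12-diol | COc1ccc(COC[C@]23O[C@@H]3[C@H](O)[C@H](CCO)C[C@@H](O[Si](C(C)C)(C(C)C)C(C)C)[C@@H]2C)cc1 | intermediate
21 | 1α,5α-epoxy-6α-hydroxy C12 aldehyde (not isolated) | COc1ccc(COC[C@]23O[C@@H]3[C@H](O)[C@H](CC=O)C[C@@H](O[Si](C(C)C)(C(C)C)C(C)C)[C@@H]2C)cc1 | intermediate
22 | lactol O6–C12(OH), either anomer (not isolated) | C1C(O)O[C@@H]2[C@H]1C[C@@H](O[Si](C(C)C)(C(C)C)C(C)C)[C@H](C)[C@]3(COCc4ccc(OC)cc4)O[C@H]23 | intermediate
23 | cis-fused γ-lactone with 1α,5α-epoxide, C2 OPMB, 9β-OTIPS, 10α-methyl | C1C(=O)O[C@@H]2[C@H]1C[C@@H](O[Si](C(C)C)(C(C)C)C(C)C)[C@H](C)[C@]3(COCc4ccc(OC)cc4)O[C@H]23 | intermediate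
24 | C11-(dimethylaminomethyl) derivative of 23 (C11 epimers) | CN(C)CC1C(=O)O[C@@H]2[C@H]1C[C@@H](O[Si](C(C)C)(C(C)C)C(C)C)[C@H](C)[C@]3(COCc4ccc(OC)cc4)O[C@H]23 | intermediate
25 | trimethylammonium iodide of 24 (not isolated) | C[N+](C)(C)CC1C(=O)O[C@@H]2[C@H]1C[C@@H](O[Si](C(C)C)(C(C)C)C(C)C)[C@H](C)[C@]3(COCc4ccc(OC)cc4)O[C@H]23.[I-] | intermediate
26 | α-methylene lactone with 1α,5α-epoxide, C2 OPMB, 9β-OTIPS | C=C1C(=O)O[C@@H]2[C@H]1C[C@@H](O[Si](C(C)C)(C(C)C)C(C)C)[C@H](C)[C@]3(COCc4ccc(OC)cc4)O[C@H]23 | intermediate
27 | 2,3-epoxy alcohol: as 26 with free C2–OH | C=C1C(=O)O[C@@H]2[C@H]1C[C@@H](O[Si](C(C)C)(C(C)C)C(C)C)[C@H](C)[C@]3(CO)O[C@H]23 | intermediate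
28 | 5β-(3-methylbutanoyloxy) 1α,2-diol | C=C1C(=O)O[C@@H]2[C@H]1C[C@@H](O[Si](C(C)C)(C(C)C)C(C)C)[C@H](C)[C@@](O)(CO)[C@H]2OC(=O)CC(C)C | intermediate
29 | α-hydroxy aldehyde (C2 = CHO on C1, 1α-OH) | C=C1C(=O)O[C@@H]2[C@H]1C[C@@H](O[Si](C(C)C)(C(C)C)C(C)C)[C@H](C)[C@@](O)(C=O)[C@H]2OC(=O)CC(C)C | intermediate
30 | (Z)-1-bromoprop-1-ene | C/C=C\Br | starting material
31 | (Z)-allylic alcohol, C2 carbinol (both epimers) | C=C1C(=O)O[C@@H]2[C@H]1C[C@@H](O[Si](C(C)C)(C(C)C)C(C)C)[C@H](C)[C@@](O)(C(O)/C=C\C)[C@H]2OC(=O)CC(C)C | intermediate
32 | 9-O-triisopropylsilyl ether of the target | C=C1C(=O)O[C@@H]2[C@H]1C[C@@H](O[Si](C(C)C)(C(C)C)C(C)C)[C@H](C)[C@@](O)(C(=O)/C=C\C)[C@H]2OC(=O)CC(C)C | intermediate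
33 | (3aS,5R,6S,7S,8S,8aR)-7-[(2Z)-but-2-enoyl]-5,7-dihydroxy-6-methyl-3-methylidene-2-oxooctahydro-2H-cyclohepta[b]furan-8-yl 3-methylbutanoate (CNP0186412.2) | C=C1C(=O)O[C@@H]2[C@H]1C[C@@H](O)[C@H](C)[C@@](O)(C(=O)/C=C\C)[C@H]2OC(=O)CC(C)C | target

## Step count and least certain steps

Total: 23 steps. Longest linear sequence: 20 steps (steps 1–3 or steps 4–6, then steps 7–23).

**Step 7 (key step).**
- What may go wrong: the carbenoid may fail to cyclopropanate the trisubstituted enol ether cleanly. The carbon framework of that alkene is trans-disubstituted, a pattern that carbenoids of bulky dirhodium prolinates engage slowly. Carbenoid dimerisation, electrocyclisation of 11, zwitterionic [3+2] annulation or closure with the alkenyl groups trans (no Cope rearrangement at ambient temperature) may then compete, and the enantioselectivity may fall.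
- Fallback: leave the C10 methyl out of the cycloaddition. Setting out from 2, cross-metathesis with but-3-en-2-one gives (E)-6-(tert-butyldimethylsilyloxy)hex-3-en-2-one F1, and enol silylation gives (E)-2,6-bis(tert-butyldimethylsilyloxy)hexa-1,3-diene F2, whose 1,1-disubstituted enol ether is a proven partner. With 11 and the same catalyst, the 3-unsubstituted cis-divinylcyclopropane F3 rearranges to the 10-desmethyl cycloheptadiene ester F4, and buffered fluoride gives the 10-desmethyl keto ester F5. Its doubly activated C10 methylene (α to the ketone and allylic) is deprotonated with LiN(SiMe3)2 and methylated with iodomethane, with DBU equilibration if the kinetic face is the wrong one; the all-cis arrangement, with the methyl pseudo-axial and free of A(1,2) strain with the ester, is expected to be favoured at equilibrium. This comes back to the route at 14. The price is that C10 is then under thermodynamic and not catalyst control.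

**Step 9.**
- What may go wrong: poor facial selectivity, because the catalyst must overrule the substrate's preference for hydride attack anti to the adjacent methyl (a mismatched case). A slow reduction would also give time for epimerisation at C10.
- Fallback: accept substrate control and invert. Setting out from 14, LiBH(s-Bu)3 in THF at −78 °C attacks from the β-face and gives the 9α-hydroxy ester F6. A Mitsunobu reaction with 4-nitrobenzoic acid, PPh3 and diisopropyl azodicarboxylate gives the 9β-(4-nitrobenzoate) F7 with inversion, and K2CO3 in methanol releases 15, where the route is rejoined.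

**Step 19.**
- What may go wrong: ionisation at the tertiary C1 with capture of the carboxylate there, migration of the new ester from O5 to the primary O2 under the transesterifying titanium alkoxide, or incomplete conversion at the hindered C5.
- Fallback: rely on plain SN2 sterics instead of chelation. Setting out from 26, where C2 is still a PMB ether and no hydroxyl is free, caesium 3-methylbutanoate (from the acid and Cs2CO3) with 18-crown-6 in warm DMF can attack only the secondary C5 and gives the 5β-isovalerate 1α-hydroxy PMB ether F8. DDQ then removes the PMB group and the route is rejoined at 28. The weakness is the exposure of the methylene lactone to a warm carboxylate.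

**Step 21.**
- What may go wrong: slow oxidative addition of the alkenyl bromide, so that the hindered α-hydroxy aldehyde stays in contact with Lewis-acidic chromium salts and undergoes an α-ketol shift with ring expansion; or partial loss of the Z geometry during transmetalation.
- Fallback: bring in C3–C4 as an alkyne. Setting out from 29, 1-propynylmagnesium bromide (CH3C≡CMgBr) in THF at −78 °C adds to the aldehyde only and gives the propargylic alcohol F9. Semi-hydrogenation over Pd/CaCO3 poisoned with Pb(OAc)2 and quinoline, stopped at one equivalent of H2, gives 31, where the route is rejoined.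

## Further compounds

F1 | step 7 | (E)-6-(tert-butyldimethylsilyloxy)hex-3-en-2-one | CC(=O)/C=C/CCO[Si](C)(C)C(C)(C)C
F2 | step 7 | (E)-2,6-bis(tert-butyldimethylsilyloxy)hexa-1,3-diene | C=C(O[Si](C)(C)C(C)(C)C)/C=C/CCO[Si](C)(C)C(C)(C)C
F3 | step 7 | 3-unsubstituted cis-divinylcyclopropane, methyl 2-(tert-butyldimethylsilyloxy)-1-[(E)-2-(tert-butyldimethylsilyloxy)ethenyl]-2-[(E)-4-(tert-butyldimethylsilyloxy)but-1-en-1-yl]cyclopropane-1-carboxylate (alkenyl groups cis) | COC(=O)[C@@]1(/C=C/O[Si](C)(C)C(C)(C)C)C[C@]1(O[Si](C)(C)C(C)(C)C)/C=C/CCO[Si](C)(C)C(C)(C)C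
F4 | step 7 | 10-desmethyl cycloheptadiene ester (as 13 with C10 methylene) | COC(=O)C1=C[C@H](O[Si](C)(C)C(C)(C)C)[C@H](CCO[Si](C)(C)C(C)(C)C)C=C(O[Si](C)(C)C(C)(C)C)C1
F5 | step 7 | 10-desmethyl keto ester (as 14 with C10 methylene) | COC(=O)C1=C[C@H](O[Si](C)(C)C(C)(C)C)[C@H](CCO[Si](C)(C)C(C)(C)C)CC(=O)C1
F6 | step 9 | 9α-hydroxy ester (C9 epimer of 15) | COC(=O)C1=C[C@H](O[Si](C)(C)C(C)(C)C)[C@H](CCO[Si](C)(C)C(C)(C)C)C[C@H](O)[C@@H]1C
F7 | step 9 | 9β-(4-nitrobenzoate) of 15 | COC(=O)C1=C[C@H](O[Si](C)(C)C(C)(C)C)[C@H](CCO[Si](C)(C)C(C)(C)C)C[C@@H](OC(=O)c2ccc(cc2)[N+](=O)[O-])[C@@H]1C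
F8 | step 19 | 5β-(3-methylbutanoyloxy) 1α-hydroxy C2 4-methoxybenzyl ether (PMB ether of 28) | C=C1C(=O)O[C@@H]2[C@H]1C[C@@H](O[Si](C(C)C)(C(C)C)C(C)C)[C@H](C)[C@@](O)(COCc3ccc(OC)cc3)[C@H]2OC(=O)CC(C)C
F9 | step 21 | propargylic alcohol, C2 carbinol bearing prop-1-ynyl (both epimers) | C=C1C(=O)O[C@@H]2[C@H]1C[C@@H](O[Si](C(C)C)(C(C)C)C(C)C)[C@H](C)[C@@](O)(C(O)C#CC)[C@H]2OC(=O)CC(C)C
A1 | alternative 1 | methyl (Z)-2-(bromomethyl)alk-2-enoate with C6 aldehyde, 5-isovalerate, C1/C2 spiro-acetonide, 9-OTBS and 10-methyl | COC(=O)C(/CBr)=C/C[C@@H](O[Si](C)(C)C(C)(C)C)[C@H](C)[C@@]1(COC(C)(C)O1)[C@H](C=O)OC(=O)CC(C)C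
A2 | alternative 1 | cis-fused α-methylene lactone on the cycloheptane with C1/C2 spiro-acetonide, 9-OTBS and 5-isovalerate | C=C1C(=O)O[C@@H]2[C@H]1C[C@@H](O[Si](C)(C)C(C)(C)C)[C@H](C)[C@@]3(COC(C)(C)O3)[C@H]2OC(=O)CC(C)C
A3 | alternative 2 | oxepan-2-one with 3-(4-methoxybenzyloxy) (either epimer), 4,5-trans-acetonide, 6-(2-triisopropylsilyloxyethyl) and 7-[(Z)-prop-1-enyl], the last two cis | O=C1O[C@@H](/C=C\C)[C@@H](CCO[Si](C(C)C)(C(C)C)C(C)C)[C@H]2OC(C)(C)O[C@@H]2C1OCc1ccc(OC)cc1
A4 | alternative 2 | cyclohept-3-ene-1-carboxylic acid with C1 OPMB, C10 methyl, C5/C6 acetonide and C7 silyloxyethyl arm | OC(=O)[C@]1(OCc2ccc(OC)cc2)[C@@H](C)C=C[C@@H](CCO[Si](C(C)C)(C(C)C)C(C)C)[C@H]2OC(C)(C)O[C@H]12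
A5 | alternative 3 | γ-lactone with C7 2-oxoethyl arm (C9 aldehyde) and C6 side chain bearing 5-OTES and the (Z)-2-(trimethylsilylmethyl)but-2-enyl unit | O=C1C[C@H](CC=O)[C@@H](O1)[C@H](O[Si](CC)(CC)CC)/C(C[Si](C)(C)C)=C/C
A6 | alternative 3 | cis-fused lactone on the cycloheptane with 9-hydroxyl, 10-methyl, exocyclic C1=C2 methylene and 5-OTES | O=C1C[C@@H]2C[C@@H](O)[C@H](C)C(=C)[C@@H](O[Si](CC)(CC)CC)[C@@H]2O1
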